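**Retrosynthetic overview**

1. Numbering: naphthalene A has C1 (axis), C2 (OH), C4 and C5 (OMe), C7 (CH3); naphthalene B has C1' (axis), C2' (CH3), C3', C4' (OH), C4a', C5' (OMe), C6' (OH), C8a'; ring B1 is C1'-C2'-C3'-C4'-C4a'-C8a' and ring B2 is its benzo partner.
2. Feature used: C1' and C4' of ring B1 sit on the neighbouring carbons C8a' and C4a' of ring B2 just as the aryl-bearing carbinol carbon and the lactone carbonyl of a 3-arylphthalide do, and C2' (with its methyl) plus C3' are the beta and alpha carbons of a crotonate. Ring B1 is therefore cut at C1'-C2' and C3'-C4' (phthalide-anion Michael-Dieckmann annulation, then loss of water), with a temporary ester on C3'.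
3. The 3-arylphthalide is cut at C1-C1', so the future axis is made as an sp3 carbon: ortho-lithiated 3-(benzyloxy)-2-methoxybenzamide (ring B2, from 2,3-dihydroxybenzoic acid) adds to the C1 aldehyde of benzyl-protected naphthol A, and lactonisation follows.
4. Naphthalene A: the oxygenated ring C1-C4 is closed by Claisen condensation of an aryl acetone made from 2-methoxy-4-methylbenzoic acid (ortho-methylation, lateral acylation); benzylation at O2, methylation at O4 and formylation at C1 follow.
5. Ring order: oxygenated ring of naphthalene A, lactone ring (temporary), ring B1; end game: saponification, decarboxylation at C3', hydrogenolysis of both benzyl ethers.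

Key step: step 13

Assumption: the SMILES fixes no configuration at the C1-C1' axis, so the racemic biaryl is taken as the target and no stereocentre has to be controlled.

**Route**

Step 1
Reactants: 1 2-methoxy-4-methylbenzoic acid
Product: 2 2-methoxy-4,6-dimethylbenzoic acid
Conditions: s-BuLi (2.2 equiv), TMEDA, THF, −78 °C; MeI; then aq. HCl
Reagents that add atoms: iodomethane, CI
Why: Carboxylate-directed ortho-lithiation (directed ortho metalation of the unprotected acid) should take the only position ortho to the lithium carboxylate, C6, and the aryllithium is then methylated by MeI.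

Step 2
Reactants: 2 2-methoxy-4,6-dimethylbenzoic acid
Product: 3 methyl 2-methoxy-4,6-dimethylbenzoate
Conditions: MeI, K2CO3, DMF, rt
Reagents that add atoms: iodomethane, CI
Why: SN2 O-alkylation of the potassium carboxylate (Williamson-type esterification) is insensitive to the two ortho substituents that would slow a Fischer esterification.

Step 3
Reactants: 3 methyl 2-methoxy-4,6-dimethylbenzoate
Product: 4 methyl 2-methoxy-4-methyl-6-(2-oxopropyl)benzoate
Conditions: LiN(i-Pr)2, THF, −78 °C; N-methoxy-N-methylacetamide, −78 °C to 0 °C; cold aq. HCl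
Reagents that add atoms: N-methoxy-N-methylacetamide, CC(=O)N(C)OC
Why: Lateral lithiation of the ortho-toluate gives the ester-conjugated benzylic anion of the C6 methyl group, which acylates the Weinreb amide through a stable tetrahedral lithium chelate (no over-addition), while the two ortho substituents shield the ester from self-condensation.

Step 4
Reactants: 4 methyl 2-methoxy-4-methyl-6-(2-oxopropyl)benzoate
Product: 5 8-methoxy-6-methylnaphthalene-1,3-diol
Conditions: NaH (2.5 equiv), THF, 0 °C to reflux, Ar; then aq. HCl
Reagents that add atoms: none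
Why: Intramolecular Claisen (Dieckmann-type) condensation of the methyl ketone enolate onto the benzoate closes the six-membered ring, and the 1,3-diketone enolises to the aromatic naphthalenediol, whose deprotonation drives the equilibrium.

Step 5
Reactants: 5 8-methoxy-6-methylnaphthalene-1,3-diol
Product: 6 3-(benzyloxy)-8-methoxy-6-methylnaphthalen-1-ol
Conditions: BnBr (1.0 equiv), K2CO3 (1.1 equiv), acetone, rt, Ar
Reagents that add atoms: benzyl bromide, BrCc1ccccc1
Why: Williamson etherification with one equivalent of halide should go first to the unhindered C3 hydroxyl, because the C1 hydroxyl is hydrogen-bonded to and screened by the peri methoxy group.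

Step 6
Reactants: 6 3-(benzyloxy)-8-methoxy-6-methylnaphthalen-1-ol
Product: 7 3-(benzyloxy)-1,8-dimethoxy-6-methylnaphthalene
Conditions: NaH, MeI, DMF, 0 °C to rt
Reagents that add atoms: iodomethane, CI
Why: Williamson methylation of the remaining peri hydroxyl, for which irreversible deprotonation by NaH overcomes the intramolecular hydrogen bond.

Step 7
Reactants: 7 3-(benzyloxy)-1,8-dimethoxy-6-methylnaphthalene
Product: 8 2-(benzyloxy)-4,5-dimethoxy-7-methyl-1-naphthaldehyde
Conditions: POCl3, DMF, 0 °C to 60 °C; then ice-water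
Reagents that add atoms: N,N-dimethylformamide, CN(C)C=O; water, O
Why: Vilsmeier-Haack formylation should attack the alpha carbon C4 of 7 (C1 of naphthalene A), which is ortho to the benzyloxy group and para to a methoxy group and so is the most nucleophilic position.

Step 8
Reactants: 9 2,3-dihydroxybenzoic acid
Product: 10 methyl 2,3-dihydroxybenzoate
Conditions: MeOH, H2SO4 (cat.), reflux
Reagents that add atoms: methanol, CO
Why: Fischer esterification, which leaves the catechol untouched.

Step 9
Reactants: 10 methyl 2,3-dihydroxybenzoate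
Product: 11 methyl 3-(benzyloxy)-2-hydroxybenzoate
Conditions: BnBr (1.0 equiv), K2CO3 (1.1 equiv), acetone, reflux
Reagents that add atoms: benzyl bromide, BrCc1ccccc1
Why: Regioselective Williamson etherification, since the C2 hydroxyl is held in a hydrogen bond to the ester carbonyl and the C3 phenoxide is formed and alkylated preferentially.

Step 10
Reactants: 11 methyl 3-(benzyloxy)-2-hydroxybenzoate
Product: 12 methyl 3-(benzyloxy)-2-methoxybenzoate
Conditions: MeI, K2CO3, DMF, 50 °C
Reagents that add atoms: iodomethane, CI
Why: Williamson methylation of the chelated C2 phenol under slightly more forcing conditions.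

Step 11
Reactants: 12 methyl 3-(benzyloxy)-2-methoxybenzoate
Product: 13 3-(benzyloxy)-N,N-diethyl-2-methoxybenzamide
Conditions: AlMe3, Et2NH, toluene, 0 °C to 90 °C; then aq. HCl
Reagents that add atoms: diethylamine, CCNCC
Why: Weinreb-type aminolysis, in which Me2AlNEt2 formed from AlMe3 and Et2NH converts the methyl ester directly into the tertiary amide needed as the directing group.

Step 12
Reactants: 13 3-(benzyloxy)-N,N-diethyl-2-methoxybenzamide; 8 2-(benzyloxy)-4,5-dimethoxy-7-methyl-1-naphthaldehyde
Product: 15 racemic 6-(benzyloxy)-3-[2-(benzyloxy)-4,5-dimethoxy-7-methylnaphthalen-1-yl]-7-methoxyisobenzofuran-1(3H)-one, via hydroxy amide 14 (not isolated)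
Conditions: 13, s-BuLi, TMEDA, THF, −78 °C; add 8, −78 °C to 0 °C; H2O; then TsOH·H2O (cat.), toluene, 90 °C
Reagents that add atoms: none
Why: Amide-directed ortho-lithiation (directed ortho metalation) at C6, the only free position ortho to the amide, is followed by 1,2-addition to the aldehyde and acid-promoted lactonisation of the benzylic alcohol onto the neighbouring amide with loss of volatile diethylamine; the new stereocentre C3 forms racemic and is destroyed in step 13.

Step 13
Reactants: 15 racemic 6-(benzyloxy)-3-[2-(benzyloxy)-4,5-dimethoxy-7-methylnaphthalen-1-yl]-7-methoxyisobenzofuran-1(3H)-one; 16 methyl (E)-but-2-enoate (methyl crotonate)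
Product: 19 methyl 7-(benzyloxy)-4-[2-(benzyloxy)-4,5-dimethoxy-7-methylnaphthalen-1-yl]-1-hydroxy-8-methoxy-3-methyl-2-naphthoate (racemic about the axis), via Michael adduct lactone ester 17 (not isolated), via hydroxy tetralone keto ester 18 (not isolated)
Conditions: LiN(i-Pr)2, THF, −78 °C; 16, −78 °C to rt; aq. HCl; then TsOH·H2O (cat.), toluene, 80 °C
Reagents that add atoms: none
Why: LiN(i-Pr)2 removes the C3 proton of the phthalide (doubly benzylic, alpha to oxygen, vinylogous to the lactone carbonyl) to give a 1-oxidoisobenzofuran-type anion that adds through the future C1' to the beta carbon of the crotonate (C1'-C2'), and the ester enolate so formed attacks the lactone carbonyl (C3'-C4') with release of the C1' alkoxide. The closest known reaction type is the phthalide-anion Michael-Dieckmann annulation (a Hauser-Kraus-type annulation without a leaving group, finished by dehydration), and oxidoisobenzofuran species derived from 3-arylphthalides are known to annulate with unsaturated esters to 4-aryl-1-naphthols, so this is that reaction on a more hindered donor. Ring B1 is closed by a 6-exo-trig Dieckmann attack, which can equally be seen as collapse of a formal [4+2] adduct of the oxidoisobenzofuran. Acid then ionises the tertiary diaryl carbinol at C1', and loss of the C2' proton plus enolisation of the keto ester aromatise the ring without an oxidant. The two sp3 stereocentres of 17 and 18 vanish on aromatisation and the C1-C1' axis arises racemic, so no stereocontrol is needed. The step needs 1,4- over 1,2-addition and a single direction of elimination, which are secured by the soft delocalised anion, by the lactone carbonyl being the only electrophile within reach of the enolate, and by C2' being the only hydrogen-bearing neighbour of C1'.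

Step 14
Reactants: 19 methyl 7-(benzyloxy)-4-[2-(benzyloxy)-4,5-dimethoxy-7-methylnaphthalen-1-yl]-1-hydroxy-8-methoxy-3-methyl-2-naphthoate
Product: 20 7-(benzyloxy)-4-[2-(benzyloxy)-4,5-dimethoxy-7-methylnaphthalen-1-yl]-1-hydroxy-8-methoxy-3-methyl-2-naphthoic acid
Conditions: KOH, DMSO/H2O, 100 °C, Ar; then aq. HCl
Reagents that add atoms: potassium hydroxide, [K+].[OH-]
Why: Saponification (acyl-oxygen ester hydrolysis) of the hindered, hydrogen-bonded methyl ester under forcing hydroxide conditions that benzyl and methyl aryl ethers tolerate.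

Step 15
Reactants: 20 7-(benzyloxy)-4-[2-(benzyloxy)-4,5-dimethoxy-7-methylnaphthalen-1-yl]-1-hydroxy-8-methoxy-3-methyl-2-naphthoic acid
Product: 21 2,6'-bis(benzyloxy)-4,5,5'-trimethoxy-2',7-dimethyl-[1,1'-binaphthalen]-4'-ol (racemic)
Conditions: Cu2O (cat.), 1,10-phenanthroline (cat.), NMP/quinoline, 160 °C, Ar
Reagents that add atoms: none
Why: Copper-catalysed protodecarboxylation of the ortho-hydroxy naphthoic acid, eased by the electron-rich ring and by relief of strain between the flanking hydroxyl and methyl groups.

Step 16
Reactants: 21 2,6'-bis(benzyloxy)-4,5,5'-trimethoxy-2',7-dimethyl-[1,1'-binaphthalen]-4'-ol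
Product: 22 4,5,5'-trimethoxy-2',7-dimethyl-[1,1'-binaphthalene]-2,4',6'-triol (racemic target)
Conditions: H2 (1 atm), Pd/C, EtOAc/MeOH, rt
Reagents that add atoms: none
Why: Catalytic hydrogenolysis of the two benzyl aryl ethers over Pd/C should leave the methyl ethers and the naphthalene rings untouched and give the target.

**Compound list**

1 | 2-methoxy-4-methylbenzoic acid | COc1cc(C)ccc1C(=O)O | starting material
2 | 2-methoxy-4,6-dimethylbenzoic acid | COc1cc(C)cc(C)c1C(=O)O | intermediate
3 | methyl 2-methoxy-4,6-dimethylbenzoate | COC(=O)c1c(C)cc(C)cc1OC | intermediate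
4 | methyl 2-methoxy-4-methyl-6-(2-oxopropyl)benzoate | COC(=O)c1c(CC(C)=O)cc(C)cc1OC | intermediate
5 | 8-methoxy-6-methylnaphthalene-1,3-diol | COc1cc(C)cc2cc(O)cc(O)c12 | intermediate
6 | 3-(benzyloxy)-8-methoxy-6-methylnaphthalen-1-ol | COc1cc(C)cc2cc(OCc3ccccc3)cc(O)c12 | intermediate
7 | 3-(benzyloxy)-1,8-dimethoxy-6-methylnaphthalene | COc1cc(C)cc2cc(OCc3ccccc3)cc(OC)c12 | intermediate
8 | 2-(benzyloxy)-4,5-dimethoxy-7-methyl-1-naphthaldehyde | COc1cc(C)cc2c(C=O)c(OCc3ccccc3)cc(OC)c12 | intermediate
9 | 2,3-dihydroxybenzoic acid | O=C(O)c1cccc(O)c1O | starting material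
10 | methyl 2,3-dihydroxybenzoate | COC(=O)c1cccc(O)c1O | intermediate
11 | methyl 3-(benzyloxy)-2-hydroxybenzoate | COC(=O)c1cccc(OCc2ccccc2)c1O | intermediate
12 | methyl 3-(benzyloxy)-2-methoxybenzoate | COC(=O)c1cccc(OCc2ccccc2)c1OC | intermediate
13 | 3-(benzyloxy)-N,N-diethyl-2-methoxybenzamide | CCN(CC)C(=O)c1cccc(OCc2ccccc2)c1OC | intermediate
14 | racemic 3-(benzyloxy)-6-{[2-(benzyloxy)-4,5-dimethoxy-7-methylnaphthalen-1-yl](hydroxy)methyl}-N,N-diethyl-2-methoxybenzamide (not isolated) | CCN(CC)C(=O)c1c(C(O)c2c(OCc3ccccc3)cc(OC)c3c(OC)cc(C)cc23)ccc(OCc2ccccc2)c1OC | intermediate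
15 | racemic 6-(benzyloxy)-3-[2-(benzyloxy)-4,5-dimethoxy-7-methylnaphthalen-1-yl]-7-methoxyisobenzofuran-1(3H)-one | O=C1OC(c2c(OCc3ccccc3)cc(OC)c3c(OC)cc(C)cc23)c2ccc(OCc3ccccc3)c(OC)c12 | intermediate
16 | methyl (E)-but-2-enoate (methyl crotonate) | C/C=C/C(=O)OC | starting material
17 | methyl 3-{5-(benzyloxy)-1-[2-(benzyloxy)-4,5-dimethoxy-7-methylnaphthalen-1-yl]-4-methoxy-3-oxo-1,3-dihydroisobenzofuran-1-yl}butanoate (racemic diastereomer mixture, present as its lithium ester enolate, drawn as the neutral ester; not isolated) | COC(=O)CC(C)C1(c2c(OCc3ccccc3)cc(OC)c3c(OC)cc(C)cc23)OC(=O)c2c(OC)c(OCc3ccccc3)ccc12 | intermediate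
18 | methyl 7-(benzyloxy)-4-[2-(benzyloxy)-4,5-dimethoxy-7-methylnaphthalen-1-yl]-4-hydroxy-8-methoxy-3-methyl-1-oxo-1,2,3,4-tetrahydronaphthalene-2-carboxylate (racemic diastereomer mixture; not isolated) | COC(=O)C1C(C)C(O)(c2c(OCc3ccccc3)cc(OC)c3c(OC)cc(C)cc23)c2ccc(OCc3ccccc3)c(OC)c2C1=O | intermediate
19 | methyl 7-(benzyloxy)-4-[2-(benzyloxy)-4,5-dimethoxy-7-methylnaphthalen-1-yl]-1-hydroxy-8-methoxy-3-methyl-2-naphthoate (racemic about the axis) | COC(=O)c1c(C)c(-c2c(OCc3ccccc3)cc(OC)c3c(OC)cc(C)cc23)c2ccc(OCc3ccccc3)c(OC)c2c1O | intermediate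
20 | 7-(benzyloxy)-4-[2-(benzyloxy)-4,5-dimethoxy-7-methylnaphthalen-1-yl]-1-hydroxy-8-methoxy-3-methyl-2-naphthoic acid (racemic about the axis) | OC(=O)c1c(C)c(-c2c(OCc3ccccc3)cc(OC)c3c(OC)cc(C)cc23)c2ccc(OCc3ccccc3)c(OC)c2c1O | intermediate
21 | 2,6'-bis(benzyloxy)-4,5,5'-trimethoxy-2',7-dimethyl-[1,1'-binaphthalen]-4'-ol (racemic about the axis) | Cc1cc(O)c2c(OC)c(OCc3ccccc3)ccc2c1-c1c(OCc2ccccc2)cc(OC)c2c(OC)cc(C)cc12 | intermediate
22 | 4,5,5'-trimethoxy-2',7-dimethyl-[1,1'-binaphthalene]-2,4',6'-triol (racemic about the axis) | COc1cc(C)cc2c(-c3c(C)cc(O)c4c(OC)c(O)ccc34)c(O)cc(OC)c12 | target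

**Step count and risk**

Total step count: 16. Longest linear sequence: 12 steps (steps 1 to 7, then 12 to 16, from compound 1).

Steps most likely to fail:

1. Step 13. The conjugate addition of the hindered tertiary anion to the beta-substituted crotonate may be slow or may revert (retro-Michael) before the Dieckmann closure, so that the phthalide is recovered and the crotonate oligomerises. Fallback, from 15: the same anion is trapped on oxygen (LiN(i-Pr)2, t-BuMe2SiCl, THF, −78 °C) to give the 1-silyloxy-3-arylisobenzofuran F1, a neutral and very reactive diene. Thermal Diels-Alder reaction of F1 with 16 (toluene, sealed tube, 80 to 110 °C) should give the oxygen-bridged cycloadduct F2, with the silyloxy terminus next to the ester-bearing carbon. TsOH·H2O in wet toluene then opens the silyl ketal bridge to 18 and dehydrates it. This is the known silyloxyisobenzofuran route from 3-arylphthalides to 4-aryl-1-naphthols, and it comes back to the route at 19.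

2. Step 5. Site selectivity between the two hydroxyls may be poor (alkylation at O1, double alkylation, or C-benzylation at C2 or C4), and the electron-rich diol may oxidise in air. Fallback, from 5: the bulky silyl chloride i-Pr3SiCl (imidazole, DMF, 0 °C) should silylate only the unhindered O3 and cannot C-alkylate, giving the 3-O-silyl ether F3. Methylation of the peri hydroxyl (MeI, K2CO3, acetone, reflux) gives the silyl methyl ether F4, n-Bu4NF in THF frees 4,5-dimethoxy-7-methylnaphthalen-2-ol F5, and ordinary benzylation (BnBr, K2CO3, DMF) comes back to the route at 7.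

3. Step 12. s-BuLi may deprotonate the benzylic CH2 of the benzyl ether (followed by Wittig rearrangement) or the carbon ortho to the benzyloxy group, in competition with the amide-directed lithiation. Fallback, from 13: electrophilic bromination (NBS, MeCN, 0 °C to rt) para to the benzyloxy group should give the 6-bromo amide F6. Bromine-lithium exchange with n-BuLi at −78 °C is faster than any deprotonation and gives the same aryllithium, which is added to 8 and lactonised as before (through 14). The fallback comes back to the route at 15.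

**Further compounds**

F1 | step 13 | tert-butyl({6-(benzyloxy)-3-[2-(benzyloxy)-4,5-dimethoxy-7-methylnaphthalen-1-yl]-7-methoxyisobenzofuran-1-yl}oxy)dimethylsilane | CC(C)(C)[Si](C)(C)OC1=C2C(OC)=C(OCc3ccccc3)C=CC2=C(c2c(OCc3ccccc3)cc(OC)c3c(OC)cc(C)cc23)O1
F2 | step 13 | methyl 7-(benzyloxy)-4-[2-(benzyloxy)-4,5-dimethoxy-7-methylnaphthalen-1-yl]-1-[(tert-butyldimethylsilyl)oxy]-8-methoxy-3-methyl-1,2,3,4-tetrahydro-1,4-epoxynaphthalene-2-carboxylate (racemic diastereomer mixture) | COC(=O)C1C(C)C2(c3c(OCc4ccccc4)cc(OC)c4c(OC)cc(C)cc34)OC1(O[Si](C)(C)C(C)(C)C)c1c(OC)c(OCc3ccccc3)ccc12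
F3 | step 5 | 8-methoxy-6-methyl-3-[(triisopropylsilyl)oxy]naphthalen-1-ol | COc1cc(C)cc2cc(O[Si](C(C)C)(C(C)C)C(C)C)cc(O)c12
F4 | step 5 | [(4,5-dimethoxy-7-methylnaphthalen-2-yl)oxy]triisopropylsilane | COc1cc(C)cc2cc(O[Si](C(C)C)(C(C)C)C(C)C)cc(OC)c12
F5 | step 5 | 4,5-dimethoxy-7-methylnaphthalen-2-ol | COc1cc(C)cc2cc(O)cc(OC)c12
F6 | step 12 | 3-(benzyloxy)-6-bromo-N,N-diethyl-2-methoxybenzamide | CCN(CC)C(=O)c1c(Br)ccc(OCc2ccccc2)c1OC
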